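Ring A, the cyclohexadienone (C1 ketone; C2 bridge-bearing; C3 and C5 enol carbons flanking quaternary C4; C6 acyl-bearing), alternates acceptor and donor carbons. Cutting C1–C2 and C3–C4 gives a C4–C5–C6–C1 dipole, stored as a strained racemic 3,3-diethoxycyclobutanone. It also gives a C2–C3 unit, stored as the silyl ketene acetal of a dihydrocoumarin whose ring oxygen is the chromene 7′-OH beside the methylene bridge. One silylium-catalysed formal [4+2] under a confined chiral anion opens the four-membered ring, erases its configuration, joins both halves, closes ring A and sets C4. C-acylation at C6 finishes the synthesis.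

Key step: step 8

Assumption: the sense of induction of the chiral anion cannot be predicted, so the catalyst antipode that gives (S)-20 is taken from a screen. (S)-20 has the same spatial arrangement at C4 as (R)-23. The descriptor changes only because C3 and C5 swap priority. All enols are drawn in one tautomer.

Step 1
Reactants: 1 propanoic acid; 2 1-bromo-3-methylbut-2-ene (prenyl bromide)
Product: 3 rac-2,5-dimethylhex-4-enoic acid
Conditions: LiN(iPr)2 (2.1 equiv), THF, 0 °C; 2, 0 to 23 °C; 1 M HCl
Reagents that add atoms: none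
Why: SN2 C-alkylation of the carboxylic acid dianion by the allylic bromide is standard, and the α-stereocentre does not matter because it is lost in step 3.

Step 2
Reactants: 3 rac-2,5-dimethylhex-4-enoic acid
Product: 4 rac-2,5-dimethylhex-4-enoyl chloride
Conditions: (COCl)2, DMF (cat.), CH2Cl2, 0 °C
Reagents that add atoms: oxalyl chloride, O=C(Cl)C(=O)Cl
Why: Standard acid chloride formation through the catalytic chloroiminium species, driven by gas evolution, leaves the trisubstituted alkene untouched at 0 °C.

Step 3
Reactants: 4 rac-2,5-dimethylhex-4-enoyl chloride; 5 1,1-diethoxyethene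
Product: 7 rac-3,3-diethoxy-2-methyl-2-(3-methylbut-2-en-1-yl)cyclobutan-1-one, via methyl(prenyl)ketene 6 (not isolated)
Conditions: Et3N, 5 (2 equiv), MeCN, 80 °C, slow addition of 4
Reagents that add atoms: none
Why: Dehydrochlorination gives the dialkylketene, which undergoes the thermal ketene–ketene acetal [2+2] cycloaddition with the nucleophilic CH2 of 5 bonding to the ketene carbonyl carbon, so the ketal carbon (future C1) ends next to the quaternary carbon (future C4) and the product is racemic.

Step 4
Reactants: 8 2-methyl-1-(2,4,6-trihydroxyphenyl)propan-1-one; 9 3-chloro-3-methylbut-1-yne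
Product: 10 1-[2,6-dihydroxy-4-(2-methylbut-3-yn-2-yloxy)phenyl]-2-methylpropan-1-one
Conditions: DBU, CuCl2·2H2O (1 mol %), MeCN, 0 °C
Reagents that add atoms: none
Why: Copper-catalysed O-alkylation by the tertiary propargylic chloride takes the 4-OH, the only hydroxyl not hydrogen-bonded to the ketone and the most acidic one.

Step 5
Reactants: 10 1-[2,6-dihydroxy-4-(2-methylbut-3-yn-2-yloxy)phenyl]-2-methylpropan-1-one
Product: 11 1-(5,7-dihydroxy-2,2-dimethyl-2H-chromen-6-yl)-2-methylpropan-1-one
Conditions: o-xylene, 140 °C
Reagents that add atoms: none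
Why: Aromatic propargyl Claisen rearrangement, 1,5-hydrogen shift and oxa-6π electrocyclisation build the 2,2-dimethylchromene, and only the 6-acyl-5,7-dihydroxy isomer can form because the ether oxygen sits para to the acyl group.

Step 6
Reactants: 11 1-(5,7-dihydroxy-2,2-dimethyl-2H-chromen-6-yl)-2-methylpropan-1-one; 12 Meldrum's acid (2,2-dimethyl-1,3-dioxane-4,6-dione); 13 formaldehyde
Product: 17 tricyclic lactone (δ-lactone of 3-[5,7-dihydroxy-2,2-dimethyl-6-(2-methylpropanoyl)-2H-chromen-8-yl]propanoic acid closed on the 7′-OH), via methylene Meldrum acid 14 (not isolated), via Michael adduct 15 (not isolated), via lactone acid 16 (not isolated)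
Conditions: 12, 37% aq. 13, L-proline (10 mol %), MeCN, 23 °C; then pyridine, 100 °C
Reagents that add atoms: none
Why: Knoevenagel condensation, Michael addition of C8′ (the only free aromatic CH), opening of the dioxanedione by the neighbouring 7′-OH and loss of acetone and CO2 make up the known three-component route from electron-rich phenols to 3,4-dihydrocoumarins.

Step 7
Reactants: 17 tricyclic lactone
Product: 18 bis-silyl compound (5′-O-TBS ether of 17 whose lactone is converted into the O-TBS ketene acetal, a 2-silyloxy-4H-pyran ring)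
Conditions: LiN(iPr)2 (2.2 equiv), THF, −78 °C; TBSOTf (2.3 equiv), −78 °C; non-aqueous work-up
Reagents that add atoms: tert-butyldimethylsilyl triflate, CC(C)(C)[Si](C)(C)OS(=O)(=O)C(F)(F)F
Why: Kinetic deprotonation of the phenol and of the lactone α-CH2 (more acidic and less hindered than the isobutyryl CH) followed by O-silylation is standard silyl ketene acetal formation, and it is kept cold to prevent E1cB opening of the aryl ester enolate.

Step 8
Reactants: 7 rac-3,3-diethoxy-2-methyl-2-(3-methylbut-2-en-1-yl)cyclobutan-1-one; 18 bis-silyl ketene acetal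
Product: 20 (S)-2-{[5,7-dihydroxy-2,2-dimethyl-6-(2-methylpropanoyl)-2H-chromen-8-yl]methyl}-3,5-dihydroxy-4-methyl-4-(3-methylbut-2-en-1-yl)cyclohexa-2,5-dien-1-one, via tetracyclic ketal 19 (not isolated)
Conditions: chiral BINOL-derived N-triflyl imidodiphosphorimidate (IDPi) Brønsted acid (5 mol %), toluene, −60 °C; then HF·pyridine, THF, 0 °C; then 1 M HCl, THF, 23 °C
Reagents that add atoms: water, O
Why: Proposed new method: 18 silylates the acid to a silylium ion paired with the confined chiral anion, which O-silylates the ketone of 7 and heterolyses the strained, more substituted C1–C4 bond to a diethoxycarbenium ion (C1) tethered to a tetrasubstituted silyl enol ether (C4=C5), and because this opening is reversible both enantiomers of 7 and both enol ether geometries interconvert before product formation (stereoconvergent, Curtin–Hammett). C2 of 18 adds to C1 in a Mukaiyama-type step (first bond) and C4 then attacks the aryloxy(silyloxy)carbenium carbon C3 in a 6-(enolendo)-exo-trig closure of ring A (second bond), which frees the silylium ion. The closest known reaction types are the Lewis acid promoted formal [4+2] cycloaddition of 3-alkoxycyclobutanones with silyl enol ethers through 1,4-zwitterions and silylium–IDPi Mukaiyama additions to oxocarbenium ions. C4 is the only lasting stereocentre and is fixed in the ring closure by the anion paired with the C3 cation, whose pocket has to take the methyl group and turn the prenyl chain outwards, while C2 and C3 become sp2 on work-up. The step needs cleavage of C1–C4 rather than C1–C6, secured by the quaternary C4 and the more stable enol ether, and capture of C1 by 18 rather than by the prenyl alkene, secured by the much higher nucleophilicity of the ketene acetal. HF·pyridine and dilute acid then open the silyl hemiketal to the 7′-phenol and the C3 ketone and hydrolyse the C1 ketal, which gives 20.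

Step 9
Reactants: 20 (S)-des-isobutyryl compound; 21 2-methylpropanoyl chloride
Product: 23 (R)-2-{[5,7-dihydroxy-2,2-dimethyl-6-(2-methylpropanoyl)-2H-chromen-8-yl]methyl}-3,5-dihydroxy-4-methyl-4-(3-methylbut-2-en-1-yl)-6-(2-methylpropanoyl)cyclohexa-2,5-dien-1-one (target), via enol ester 22 (not isolated)
Conditions: 21 (1.05 equiv), Et3N, CH2Cl2, 0 °C; then DMAP (30 mol %), 23 to 40 °C; 1 M HCl
Reagents that add atoms: none
Why: O-acylation of the most acidic enol and DMAP-catalysed O-to-C acyl migration (Fries-type enol ester rearrangement of cyclic 1,3-diones) place the acyl group on C6, the only free ring carbon between two carbonyls, while both phenols are hydrogen-bonded and flanked and the quaternary C4 cannot epimerise.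

Compound list
1 | propanoic acid | CCC(=O)O | starting material
2 | 1-bromo-3-methylbut-2-ene | CC(C)=CCBr | starting material
3 | rac-2,5-dimethylhex-4-enoic acid | CC(C)=CCC(C)C(=O)O | intermediate
4 | rac-2,5-dimethylhex-4-enoyl chloride | CC(C)=CCC(C)C(=O)Cl | intermediate
5 | 1,1-diethoxyethene | C=C(OCC)OCC | starting material
6 | methyl(prenyl)ketene (2,5-dimethylhexa-1,4-dien-1-one) | CC(C)=CCC(C)=C=O | intermediate
7 | rac-3,3-diethoxy-2-methyl-2-(3-methylbut-2-en-1-yl)cyclobutan-1-one | CCOC1(OCC)CC(=O)C1(C)CC=C(C)C | intermediate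
8 | 2-methyl-1-(2,4,6-trihydroxyphenyl)propan-1-one | CC(C)C(=O)c1c(O)cc(O)cc1O | starting material
9 | 3-chloro-3-methylbut-1-yne | CC(C)(Cl)C#C | starting material
10 | 1-[2,6-dihydroxy-4-(2-methylbut-3-yn-2-yloxy)phenyl]-2-methylpropan-1-one | CC(C)C(=O)c1c(O)cc(OC(C)(C)C#C)cc1O | intermediate
11 | 1-(5,7-dihydroxy-2,2-dimethyl-2H-chromen-6-yl)-2-methylpropan-1-one | CC(C)C(=O)c1c(O)cc2OC(C)(C)C=Cc2c1O | intermediate
12 | Meldrum's acid | CC1(C)OC(=O)CC(=O)O1 | starting material
13 | formaldehyde | C=O | starting material
14 | 2,2-dimethyl-5-methylidene-1,3-dioxane-4,6-dione | C=C1C(=O)OC(C)(C)OC1=O | intermediate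
15 | 5-{[5,7-dihydroxy-2,2-dimethyl-6-(2-methylpropanoyl)-2H-chromen-8-yl]methyl}-2,2-dimethyl-1,3-dioxane-4,6-dione | CC(C)C(=O)c1c(O)c(CC2C(=O)OC(C)(C)OC2=O)c2OC(C)(C)C=Cc2c1O | intermediate
16 | α-carboxylic acid of lactone 17 | OC(=O)C1Cc2c(OC1=O)c(C(=O)C(C)C)c(O)c1C=CC(C)(C)Oc21 | intermediate
17 | tricyclic lactone (dihydrocoumarin closed on the 7′-OH) | O=C1CCc2c(O1)c(C(=O)C(C)C)c(O)c1C=CC(C)(C)Oc21 | intermediate
18 | 5′-O-TBS ether and O-TBS ketene acetal of 17 | CC(C)C(=O)c1c(O[Si](C)(C)C(C)(C)C)c2C=CC(C)(C)Oc2c2CC=C(O[Si](C)(C)C(C)(C)C)Oc12 | intermediate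
19 | tetracyclic ketal (ring A as 1,1-diethoxy-5-ketone, C3 as silyl aryl ketal, C4 as in 20, C2 and C3 undefined) | CCOC1(OCC)CC(=O)[C@](C)(CC=C(C)C)C2(O[Si](C)(C)C(C)(C)C)Oc3c(CC12)c4OC(C)(C)C=Cc4c(O[Si](C)(C)C(C)(C)C)c3C(=O)C(C)C | intermediate
20 | (S)-des-isobutyryl compound | CC(C)=CC[C@]1(C)C(O)=C(Cc2c(O)c(C(=O)C(C)C)c(O)c3c2OC(C)(C)C=C3)C(=O)C=C1O | intermediate
21 | 2-methylpropanoyl chloride | CC(C)C(=O)Cl | starting material
22 | C1-O-isobutyryl enol ester of 20 | CC(C)=CC[C@]1(C)C(O)=C(Cc2c(O)c(C(=O)C(C)C)c(O)c3c2OC(C)(C)C=C3)C(OC(=O)C(C)C)=CC1=O | intermediate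
23 | CNP0319758.1, (R) at C4 | CC(C)=CC[C@]1(C)C(O)=C(Cc2c(O)c(C(=O)C(C)C)c(O)c3c2OC(C)(C)C=C3)C(=O)C(C(=O)C(C)C)=C1O | target

Total step count: 9. Longest linear sequence: 6 (steps 4 to 9).

Steps most likely to fail

Step 8.
- What may go wrong: the annulation may stall after the first C–C bond because the hindered enol ether does not close onto the silylated lactone. Facial discrimination between methyl and prenyl in the closure may be poor. Cleavage of the C1–C6 bond or protodesilylation of 18 may compete.
- Fallback, from 4 and 17, back at 20: the same two bonds are made in one flask by known enolate chemistry and the enantiomers are separated afterwards. Acid chloride 4 is C-acylated onto Meldrum's acid 12 (pyridine, CH2Cl2, 0 °C) to the acyl Meldrum's acid F1. Methanolysis (MeOH, reflux) gives methyl 4,7-dimethyl-3-oxooct-6-enoate F2. Its dianion (LiN(iPr)2, 2.1 equiv, THF, −78 to 0 °C) is acylated at the γ-carbon by the lithium phenoxide of 17 to the open-chain triketo ester F3. KN(SiMe3)2 added to the same flask drives the Dieckmann closure to racemic 20 F4. Fractional crystallisation of the 1-phenylethylammonium salt F5 (made with the appropriate enantiomer of the amine) and acidification give 20.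

Step 3.
- What may go wrong: direct C-acylation of the very nucleophilic ketene acetal by the acid chloride, and dimerisation of the ketene, may outrun the [2+2] cycloaddition.
- Fallback, from 4, back at 7: 4 is dehydrochlorinated (Et3N, Et2O, reflux) in the presence of ethoxyacetylene, a much poorer acyl acceptor. This gives 3-ethoxy-4-methyl-4-(3-methylbut-2-en-1-yl)cyclobut-2-en-1-one F6. Strain-driven conjugate addition of ethanol (NaOEt cat., EtOH, 0 °C) then gives 7.

Step 6.
- What may go wrong: formaldehyde may couple two molecules of 11 through a methylene bridge, and the methylene Meldrum's acid may oligomerise before C8′ adds.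
- Fallback, from 11, back at 17: the one-carbon unit is first fixed on the arene. A Mannich reaction with N,N-dimethylmethyleneiminium iodide (CH2Cl2, 23 °C) gives 1-{8-[(dimethylamino)methyl]-5,7-dihydroxy-2,2-dimethyl-2H-chromen-6-yl}-2-methylpropan-1-one F7. Heating F7 with 12 in toluene exchanges the amine for the Meldrum's acid carbon by elimination–addition to give 15. Compound 15 lactonises and decarboxylates to 17 as in step 6.

Further compounds
F1 | step 8 | 5-(1-hydroxy-2,5-dimethylhex-4-en-1-ylidene)-2,2-dimethyl-1,3-dioxane-4,6-dione | CC(C)=CCC(C)C(O)=C1C(=O)OC(C)(C)OC1=O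
F2 | step 8 | methyl 4,7-dimethyl-3-oxooct-6-enoate (racemic) | CC(C)=CCC(C)C(=O)CC(=O)OC
F3 | step 8 | methyl 7-[5,7-dihydroxy-2,2-dimethyl-6-(2-methylpropanoyl)-2H-chromen-8-yl]-4-methyl-4-(3-methylbut-2-en-1-yl)-3,5-dioxoheptanoate (racemic) | COC(=O)CC(=O)C(C)(CC=C(C)C)C(=O)CCc1c(O)c(C(=O)C(C)C)c(O)c2C=CC(C)(C)Oc12
F4 | step 8 | racemic 20 | CC(C)=CCC1(C)C(O)=C(Cc2c(O)c(C(=O)C(C)C)c(O)c3c2OC(C)(C)C=C3)C(=O)C=C1O
F5 | step 8 | 1-phenylethylammonium salt of 20 (amine stereochemistry not shown) | CC(N)c1ccccc1.CC(C)=CC[C@]1(C)C(O)=C(Cc2c(O)c(C(=O)C(C)C)c(O)c3c2OC(C)(C)C=C3)C(=O)C=C1O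
F6 | step 3 | 3-ethoxy-4-methyl-4-(3-methylbut-2-en-1-yl)cyclobut-2-en-1-one (racemic) | CCOC1=CC(=O)C1(C)CC=C(C)C
F7 | step 6 | 1-{8-[(dimethylamino)methyl]-5,7-dihydroxy-2,2-dimethyl-2H-chromen-6-yl}-2-methylpropan-1-one | CC(C)C(=O)c1c(O)c(CN(C)C)c2OC(C)(C)C=Cc2c1O
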